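The data were generated by integration with constants of no real substance; scatter was added.

Do not expect the G you charge to pay back in proportion: you are taking over four flasks that differ in [G], and G dies on its own product.

in all of them: J 40 mM (held)

| run | Q | G | remark | time |
|---|---|---|---|---|
| zeta | 1.8 M | 1.5 mM | run made earlier |  |
| dusk | 1.2 M | 1.5 mM |  | 15 min |
| winter | 1.2 M | 5.0 mM |  | 15 min |
| midnight | 1.2 M | 15 mM |  | 15 min |
| noon | 1.2 M | 40 mM |  | 15 min |

- zeta (time / min: Z / %): 0.500: 0.5; 1.33: 2.1; 2.50: 3.3; 4.00: 5.9; 5.00: 7.1; 8.00: 10.2; 10.0: 11.6

(scatter of a reading: 0.3 percentage points)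

- at the start none of L is dissolved
- steps that have been proposed: Q + L + G <-> G + Z; G + Z -> X; J <-> L
- "hardly changes" means that all values lie within two and a half points (for a concentration: within two and a half percent of the largest)
- no earlier run changes the charge of G; that part of a forecast is a guess

1. amount of Z at the end, in percent of the Q charged for dusk, winter, midnight, noon, in this order
2. how the row runs (falls all the way / hardly changes / falls, then rises / rises, then falls / rises all the way)

Z forms at a rate in [Q][L][G], and G + Z -> X removes G at a rate in [G][Z]. Divide one by the other and [G] drops out, so [Z] squared grows with [G][Q][L] until G has gone. In logarithms, at held [L]: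

log (end [Z]) = constant + 0.5 log [G] + 0.5 log [Q]

The slope of Z then falls as one minus the square of [Z] over its end value. The zeta run reads that end value, neglecting the loss of Q:

early slope = 26.6 mM min⁻¹
late slope = 12.6 mM min⁻¹, at [Z] = 196 mM
end [Z] = 271 mM

Call this the death ceiling, the [Z] at which G has gone; it is the total turnover number times the charge of G. It is a loose reading, since the late slope rests on two readings with a scatter of 0.3 percentage points.

Scaled to dusk, the ceiling is 18.4 % of the Q charged. Noon lies 1.43 powers of ten higher in [G], so 0.715 higher in Z: 95.1 %. Expect the row to rise, under these ceilings. The zeta readings stop at 11.6 %, and this reckoning leaves the way back out. Leave the J pressure alone: this reckoning holds [L] at 40 mM.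

The forecast gives 15.5 %, 30 %, 44 % and 62 %, rises all the way, holding that “the plateau in Z scales roughly with √G, not G”.

The flasks give 15.6 %, 29.7 %, 42.6 % and 49.2 %: rises all the way.

    Q + L + G ⇌ G + Z (K = 29.0 M⁻¹, k = 4.60 M⁻² s⁻¹)
    G + Z → X (k = 0.00860 M⁻¹ s⁻¹)
    J ⇌ L, rate k3*(csat - [L]) (kL = 0.560 s⁻¹)

Dusk, with G at 0 %, holds 19.8 % of Z after 150 min, against the ceiling of 18.4 %. Noon ends lower than its ceiling of 95.1 %, at 49.2 %. The largest single effect there is the way back from G + Z to Q + L + G: with that step removed, noon gives 72.6 %, a gain of 23 points, which is 46 % of what is missing.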